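Time was where I began: the set-ups asked about below hold the same charges and differ in when and how those charges meet.

common to all: initiator 2.5 mol%

| run | starting material | partner | remark | time |
|---|---|---|---|---|
| south-west | 20 mM | 1 equiv | run made earlier |  |
| south-east | 20 mM | 2 equiv | run made earlier |  |
| Saturday's | 20 mM | 1.00 equiv (fed, over 15.0 min) | a stirred flask in which partner is dosed at a steady rate over 15.0 min without added volume, worked up at 15 min | 15 min |
| Friday's | 20 mM (fed, over 15.0 min) | 1.00 equiv | all but starting material at the start; starting material goes in evenly over 15.0 min, the run ends at 15 min | 15 min |
| Wednesday's | 20 mM | 1.00 equiv | everything together in a closed stirred flask, run for 15 min | 15 min |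
| Sunday's | 20 mM | 1.00 equiv | a single well-mixed tank run continuously and read at steady state, 15 min in it on average |  |

| run | time / min | target / % | starting material / % |
|---|---|---|---|
| south-west | 2.00 | 91.0 | 6.7 |
| south-west | 5.00 | 96.0 | 0 |
| south-west | 10.0 | 97.0 | 0 |
| south-west | 15.0 | 97.0 | 0 |
| south-east | 0.417 | 41.7 | 57.0 |
| south-east | 1.00 | 76.0 | 20.9 |
| south-east | 2.00 | 92.3 | 4.4 |
| south-east | 3.00 | 94.4 | 0.2 |

(scatter of a reading: 1 percentage point)

- the stated concentrations are those of everything mixed, before any reaction; amounts are the same in each set-up
- the feed brings no volume worth counting
- the earlier runs were made in a closed, stirred flask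

* the set-up with the highest amount of target at the outlet or at the end, in percent of the starting material put in ("none" if the first two lie within 2 percentage points) (Saturday's / Friday's / Wednesday's / Sunday's / none)
* amount of target at the outlet or at the end, in percent of the starting material put in, Saturday's
* amount of target at the outlet or at the end, in percent of the starting material put in, Friday's
* amount of target at the outlet or at the end, in percent of the starting material put in, Wednesday's
* amount of target at the outlet or at the end, in percent of the starting material put in, Sunday's

Doubling the partner moved the target at 2.00 min from 91.0% to 92.3%, so I treated the starting material as pseudo-first-order. The south-west run, with 6.7% left at that time, gave a first-order rate constant, as a reading, of 1.35 min⁻¹, a life of 0.740 min. Two numbers then seemed not to go together. That life is shorter than the feed of 15.0 min by a factor of 20.3, so I expected each portion of partner in Saturday's to react soon after arrival, and dosing looked free. Yet the last reading of the south-west run stood 3.00% of the charge short in target, and its target read 97.0% at both of the last times, with the starting material reading 0%. I therefore assumed that the loss needs starting material and target together, at a rate proportional to the product of their shares.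

The time integral of that product I call the overlap time. In the south-west run, with an exponential share and its complement, it comes in closed form to 0.370 min, half the life. In Saturday's the two shares run as straight lines across the feed, and the integral is the feed time over 6, or 2.50 min. The overlap time of Saturday's is longer than that of the south-west run by a factor of 6.76, so I reckoned for Saturday's a loss of 20.3% and a target near 79.7%. Wednesday's repeats the south-west recipe, so I expected it near 97.0%, above my figure for Saturday's.

The forecast named Wednesday's best with 97%, and gave 92% for Saturday's, 91% for Friday's and 90.5% for Sunday's, reasoning from “about 3% lost in proportion to conversion”. My figure for Saturday's stood lower.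

Saturday's gave 81.6%, Friday's 88.1%, Wednesday's 96.2% and Sunday's 89.0%, so Wednesday's came first.

    starting material + second chain carrier → by-product + first chain carrier (k = 6.30 × 10⁵ M⁻¹ s⁻¹)
    starting material + target → side product (k = 0.0430 M⁻¹ s⁻¹)
    partner ⇌ dormant form (K = 0.430, k = 0.00100 s⁻¹)
    initiator → 2 initiating radical (k = 3.20 × 10⁻⁴ s⁻¹)
    2 second chain carrier → ended chains (k = 1.00 × 10⁸ M⁻¹ s⁻¹)
    partner + first chain carrier ⇌ target + second chain carrier (K = 0.140, k = 9000 M⁻¹ s⁻¹)
    starting material + initiating radical → capped initiator + first chain carrier (k = 4.10 × 10⁵ M⁻¹ s⁻¹)

Saturday's ended with 18.4% of side product, more than the 3.72% of Wednesday's; for Saturday's the overlap time had reckoned a loss of 20.3%. In the neighbour of Saturday's with 2.50 equiv of partner, fed over the same 15.0 min, one equivalent has arrived after 6.00 min. Its overlap time is that over 6, 1.00 min, which scales the loss to 8.11%; that flask ended with 8.78% of side product.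

The runs come from a simulation with constants of no real substance; the scatter is artificial.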